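**Retrosynthetic overview**

1. Feature: in the isocoumarin (C1 lactone carbonyl, O2, C3, C4, C4a, C5–C8, C8a) the benzo ring (ring A) carries C1 on C8a and C4 on C4a, side by side, and C8 next to C8a bears the ring B aryloxy oxygen. An aryne across C4a–C8a, polarised by that oxygen, can take up both carbons from a malonate in one operation.
2. Disconnections, backwards: four O-benzyl groups; pyranone ring at O2–C3 (cyclodehydration of a 2-(2-oxoheptyl)benzoic acid); C3–C4 (acylation of the homophthalate CH2 with hexanoyl chloride); C4a–C4 and C8a–C1 (insertion of the 3-aryloxy-5-benzyloxybenzyne into diallyl malonate).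
3. Aryne precursor: ring B phenol and 4-(benzyloxy)-2-bromo-6-fluorobenzaldehyde are joined by SNAr (C8–O). Dakin oxidation then sets the oxygen on C8a, a retro-Brook shift sets silicon on C4a, and triflation follows.
4. Ring B phenol: olivetol is dibenzylated and dibrominated symmetrically; one bromine becomes CO2Bn, the other OH.
5. Ring order: both benzene rings are bought (olivetol, 3-bromo-5-fluorophenol); the pyranone is the only ring made and closes in step 14.

Key step: step 11

Remarks on the chemistry: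
- The triflate sits on C8a and silicon on C4a. The isomer with the two groups exchanged gives the same aryne, but this one is reached without any regiochemical choice.
- Allyl esters are used in the malonate. The C8a ester and the ring B benzyl ester are both flanked by two ortho groups, so hydroxide could not tell them apart, whereas cleavage at the allyl carbon by zerovalent palladium can.
- "Ring B aryloxy" means the 2,4-bis(benzyloxy)-5-[(benzyloxy)carbonyl]-6-pentylphenoxy group.

**Route**

Step 1
Reactants: 1 olivetol (5-pentylbenzene-1,3-diol)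
Product: 2 1,3-bis(benzyloxy)-5-pentylbenzene
Conditions: BnBr (2.3 equiv), K2CO3, DMF, 60 °C
Reagents that add atoms: benzyl bromide, BrCc1ccccc1
Why: Williamson ether synthesis; both phenoxides are alkylated by the benzylic bromide.

Step 2
Reactants: 2 1,3-bis(benzyloxy)-5-pentylbenzene
Product: 3 1,5-bis(benzyloxy)-2,4-dibromo-3-pentylbenzene
Conditions: NBS (2.05 equiv), MeCN, 0 °C to rt, dark
Reagents that add atoms: N-bromosuccinimide, O=C1CCC(=O)N1Br
Why: Electrophilic aromatic bromination: each of the two equivalent carbons flanking the pentyl group is para to one benzyloxy group and ortho to the other, whereas the carbon between the two benzyloxy groups is shielded by both, so two equivalents of NBS should stop at the symmetric dibromide.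

Step 3
Reactants: 3 1,5-bis(benzyloxy)-2,4-dibromo-3-pentylbenzene
Product: 5 benzyl 2,4-bis(benzyloxy)-5-bromo-6-pentylbenzoate, via aryllithium 4 (not isolated)
Conditions: n-BuLi (1.0 equiv), THF, −78 °C; then added to ClCO2Bn, THF, −78 °C
Reagents that add atoms: benzyl chloroformate, O=C(Cl)OCc1ccccc1
Why: Bromine–lithium exchange with one equivalent of n-BuLi outruns deprotonation and stops at the monolithio species 4, which at −78 °C adds once to the chloroformate (a second addition is blocked by the two ortho groups); because 3 is symmetric, it does not matter which bromine reacts.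

Step 4
Reactants: 5 benzyl 2,4-bis(benzyloxy)-5-bromo-6-pentylbenzoate
Product: 6 benzyl 2,4-bis(benzyloxy)-6-pentyl-5-(4,4,5,5-tetramethyl-1,3,2-dioxaborolan-2-yl)benzoate
Conditions: B2pin2, Pd(OAc)2, SPhos, KOAc, 1,4-dioxane, 100 °C
Reagents that add atoms: bis(pinacolato)diboron, CC1(C)OB(OC1(C)C)B1OC(C)(C)C(C)(C)O1
Why: Miyaura borylation: the bulky electron-rich SPhos ligand lets palladium insert into the doubly ortho-substituted C–Br bond, and the acetate base leaves the benzyl ester and ethers alone.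

Step 5
Reactants: 6 benzyl 2,4-bis(benzyloxy)-6-pentyl-5-(4,4,5,5-tetramethyl-1,3,2-dioxaborolan-2-yl)benzoate
Product: 7 benzyl 2,4-bis(benzyloxy)-5-hydroxy-6-pentylbenzoate (ring B phenol)
Conditions: H2O2 (30%), NaOH (aq), THF, 0 °C
Reagents that add atoms: hydrogen peroxide, OO
Why: Oxidation of the arylboronate by hydroperoxide (1,2-shift of the aryl group from boron to oxygen) gives the phenol at the carbon that carried boron, and cold dilute hydroxide does not reach the benzoate carbonyl, which is shielded by two ortho groups.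

Step 6
Reactants: 8 3-bromo-5-fluorophenol
Product: 9 1-(benzyloxy)-3-bromo-5-fluorobenzene
Conditions: BnBr, K2CO3, DMF, rt
Reagents that add atoms: benzyl bromide, BrCc1ccccc1
Why: Williamson ether synthesis of the phenoxide with the benzylic bromide.

Step 7
Reactants: 9 1-(benzyloxy)-3-bromo-5-fluorobenzene
Product: 11 4-(benzyloxy)-2-bromo-6-fluorobenzaldehyde, via aryllithium 10 (not isolated)
Conditions: LiN(i-Pr)2, THF, −78 °C; then DMF, −78 °C; aq. NH4Cl
Reagents that add atoms: N,N-dimethylformamide, CN(C)C=O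
Why: Deprotonation by the lithium amide (directed ortho-metalation type) takes the C–H between fluorine and bromine, the most acidic one because both halogens acidify their ortho position more than the benzyloxy group does; a lithium amide does not exchange the bromine, and at −78 °C the aryllithium 10 is formylated by DMF before it can lose lithium halide.

Step 8
Reactants: 7 benzyl 2,4-bis(benzyloxy)-5-hydroxy-6-pentylbenzoate; 11 4-(benzyloxy)-2-bromo-6-fluorobenzaldehyde
Product: 12 benzyl 2,4-bis(benzyloxy)-5-[5-(benzyloxy)-3-bromo-2-formylphenoxy]-6-pentylbenzoate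
Conditions: Cs2CO3, DMF, 80 °C
Reagents that add atoms: none
Why: Nucleophilic aromatic substitution (addition–elimination): the fluorine ortho to the formyl group is displaced through a Meisenheimer intermediate by the cesium phenoxide of 7, while the bromine, a far poorer leaving group in this mechanism, is kept for step 10.

Step 9
Reactants: 12 benzyl 2,4-bis(benzyloxy)-5-[5-(benzyloxy)-3-bromo-2-formylphenoxy]-6-pentylbenzoate
Product: 14 benzyl 2,4-bis(benzyloxy)-5-[5-(benzyloxy)-3-bromo-2-hydroxyphenoxy]-6-pentylbenzoate, via aryl formate 13 (not isolated)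
Conditions: mCPBA, CH2Cl2, rt; then K2CO3 (cat.), MeOH, 0 °C
Reagents that add atoms: 3-chloroperoxybenzoic acid, OOC(=O)c1cccc(Cl)c1
Why: Dakin-type Baeyer–Villiger oxidation: the electron-rich aryl group (para benzyloxy, ortho aryloxy) migrates in preference to hydrogen to give formate 13, which mild methanolysis cleaves without touching the hindered benzyl ester.

Step 10
Reactants: 14 benzyl 2,4-bis(benzyloxy)-5-[5-(benzyloxy)-3-bromo-2-hydroxyphenoxy]-6-pentylbenzoate
Product: 17 benzyl 2,4-bis(benzyloxy)-5-{5-(benzyloxy)-2-[(trifluoromethanesulfonyl)oxy]-3-(trimethylsilyl)phenoxy}-6-pentylbenzoate, via O-trimethylsilyl ether 15 (not isolated), via lithium 2-silylphenoxide 16 (not isolated)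
Conditions: HN(SiMe3)2, THF, 65 °C, concentrate; n-BuLi, THF, −100 °C to −78 °C; Tf2O, −78 °C
Reagents that add atoms: hexamethyldisilazane, C[Si](C)(C)N[Si](C)(C)C; trifluoromethanesulfonic anhydride, O=S(=O)(OS(=O)(=O)C(F)(F)F)C(F)(F)F
Why: Standard route to 2-silylaryl triflates: O-silylation, bromine–lithium exchange at −100 °C (faster than addition of n-BuLi to the doubly ortho-substituted benzyl ester), 1,3-shift of silicon from oxygen to the lithiated carbon (retro-Brook rearrangement) and O-triflation of the lithium phenoxide 16 place SiMe3 on C4a and OTf on C8a.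

Step 11
Reactants: 17 benzyl 2,4-bis(benzyloxy)-5-{5-(benzyloxy)-2-[(trifluoromethanesulfonyl)oxy]-3-(trimethylsilyl)phenoxy}-6-pentylbenzoate; 18 diallyl malonate
Product: 20 benzyl 2,4-bis(benzyloxy)-5-{5-(benzyloxy)-2-[(allyloxy)carbonyl]-3-[2-(allyloxy)-2-oxoethyl]phenoxy}-6-pentylbenzoate, via aryne 19 (not isolated)
Conditions: KF, 18-crown-6, THF, 0 °C to rt
Reagents that add atoms: none
Why: Fluoride attacks silicon on C4a and triflate leaves from C8a, which gives aryne 19 across C4a–C8a. The potassium enolate of 18 adds through carbon to C4a, the aryne carbon remote from the C8 aryloxy group, so that the aryl anion develops at C8a beside the σ-withdrawing oxygen; this anion closes onto one allyl ester carbonyl (4-exo-trig) to a benzocyclobutenoxide that fragments to the stabilised ester enolate, leaving CO2allyl on C8a and CH2CO2allyl on C4a. The closest known reactions are the fluoride-induced insertion of arynes into the C–C σ-bond of malonates and the acyl-alkylation of 3-alkoxy- and 3,5-dialkoxyarynes with β-keto esters. No ring persists (the four-membered ring is transient) and no stereocentre forms. The step needs regioselective addition to the unsymmetrical aryne, which the C8 aryloxy group secures by stabilising the C8a anion inductively and by distorting the aryne toward attack at C4a. It also needs the intramolecular acyl transfer to outrun protonation of the aryl anion, which is why aprotic THF with KF and 18-crown-6 is chosen over acetonitrile and only a small excess of 18 is used.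

Step 12
Reactants: 20 benzyl 2,4-bis(benzyloxy)-5-{5-(benzyloxy)-2-[(allyloxy)carbonyl]-3-[2-(allyloxy)-2-oxoethyl]phenoxy}-6-pentylbenzoate; 21 hexanoyl chloride
Product: 22 benzyl 2,4-bis(benzyloxy)-5-{5-(benzyloxy)-2-[(allyloxy)carbonyl]-3-[1-(allyloxy)-1,3-dioxooctan-2-yl]phenoxy}-6-pentylbenzoate (racemic)
Conditions: LiN(SiMe3)2 (2.2 equiv), THF, −78 °C; then 21, −78 °C; aq. NH4Cl at −78 °C
Reagents that add atoms: none
Why: Claisen-type C-acylation: LiN(SiMe3)2 removes a proton only from the benzylic CH2 next to the ester (the sole C–H acid within its reach), the lithium enolate is acylated at carbon by 21, the second equivalent of base deprotonates the more acidic β-keto ester so that acylation stops after one acyl group, and the cold quench keeps the product enolate from closing onto the aryl ester.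

Step 13
Reactants: 22 benzyl 2,4-bis(benzyloxy)-5-{5-(benzyloxy)-2-[(allyloxy)carbonyl]-3-[1-(allyloxy)-1,3-dioxooctan-2-yl]phenoxy}-6-pentylbenzoate
Product: 24 4-(benzyloxy)-2-(2-oxoheptyl)-6-(ring B aryloxy)benzoic acid, via beta-keto diacid 23 (not isolated)
Conditions: Pd(PPh3)4 (5 mol %), morpholine, THF, rt; then dilute HCl, rt
Reagents that add atoms: none
Why: Tsuji–Trost deallylation: zerovalent palladium ionises both allyl esters at the allyl carbon, so steric shielding of the C8a carbonyl does not matter and the ring B benzyl ester is untouched, morpholine traps the π-allyl fragments, and the α-aryl β-keto acid in 23 loses CO2 at room temperature.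

Step 14
Reactants: 24 4-(benzyloxy)-2-(2-oxoheptyl)-6-(ring B aryloxy)benzoic acid
Product: 25 benzyl 2,4-bis(benzyloxy)-5-{[6-(benzyloxy)-1-oxo-3-pentyl-1H-isochromen-8-yl]oxy}-6-pentylbenzoate
Conditions: TsOH·H2O (10 mol %), toluene, 80 °C, 4 Å molecular sieves
Reagents that add atoms: none
Why: Acid-catalysed cyclodehydration of a 2-(2-oxoalkyl)benzoic acid, the classical isocoumarin closure: the carboxyl oxygen adds to the ketone (6-exo-trig, bond O2–C3) and the lactol loses water to the conjugated pyranone.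

Step 15
Reactants: 25 benzyl 2,4-bis(benzyloxy)-5-{[6-(benzyloxy)-1-oxo-3-pentyl-1H-isochromen-8-yl]oxy}-6-pentylbenzoate
Product: 26 2,4-dihydroxy-5-[(6-hydroxy-1-oxo-3-pentyl-1H-isochromen-8-yl)oxy]-6-pentylbenzoic acid (CNP0439913.0)
Conditions: H2 (1 atm), 10% Pd/C, EtOAc/MeOH, rt
Reagents that add atoms: none
Why: Hydrogenolysis over palladium cleaves the three benzyl ethers and the benzyl ester under neutral conditions at room temperature, at which the salicylic acid of ring B does not decarboxylate, and the reaction is stopped after uptake of four equivalents because the C3–C4 double bond of the pyranone is reduced only slowly.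

**Compound list**

1 | olivetol (5-pentylbenzene-1,3-diol) | CCCCCc1cc(O)cc(O)c1 | starting material
2 | 1,3-bis(benzyloxy)-5-pentylbenzene | CCCCCc1cc(OCc2ccccc2)cc(OCc2ccccc2)c1 | intermediate
3 | 1,5-bis(benzyloxy)-2,4-dibromo-3-pentylbenzene | CCCCCc1c(Br)c(OCc2ccccc2)cc(OCc2ccccc2)c1Br | intermediate
4 | [2,4-bis(benzyloxy)-5-bromo-6-pentylphenyl]lithium | CCCCCc1c(Br)c(OCc2ccccc2)cc(OCc2ccccc2)c1[Li] | intermediate
5 | benzyl 2,4-bis(benzyloxy)-5-bromo-6-pentylbenzoate | CCCCCc1c(Br)c(OCc2ccccc2)cc(OCc2ccccc2)c1C(=O)OCc1ccccc1 | intermediate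
6 | benzyl 2,4-bis(benzyloxy)-6-pentyl-5-(4,4,5,5-tetramethyl-1,3,2-dioxaborolan-2-yl)benzoate | CCCCCc1c(B2OC(C)(C)C(C)(C)O2)c(OCc2ccccc2)cc(OCc2ccccc2)c1C(=O)OCc1ccccc1 | intermediate
7 | benzyl 2,4-bis(benzyloxy)-5-hydroxy-6-pentylbenzoate | CCCCCc1c(O)c(OCc2ccccc2)cc(OCc2ccccc2)c1C(=O)OCc1ccccc1 | intermediate
8 | 3-bromo-5-fluorophenol | Oc1cc(F)cc(Br)c1 | starting material
9 | 1-(benzyloxy)-3-bromo-5-fluorobenzene | Fc1cc(Br)cc(OCc2ccccc2)c1 | intermediate
10 | [4-(benzyloxy)-2-bromo-6-fluorophenyl]lithium | [Li]c1c(F)cc(OCc2ccccc2)cc1Br | intermediate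
11 | 4-(benzyloxy)-2-bromo-6-fluorobenzaldehyde | O=Cc1c(F)cc(OCc2ccccc2)cc1Br | intermediate
12 | benzyl 2,4-bis(benzyloxy)-5-[5-(benzyloxy)-3-bromo-2-formylphenoxy]-6-pentylbenzoate | O=Cc1c(Br)cc(OCc2ccccc2)cc1Oc1c(OCc2ccccc2)cc(OCc2ccccc2)c(C(=O)OCc2ccccc2)c1CCCCC | intermediate
13 | benzyl 2,4-bis(benzyloxy)-5-[5-(benzyloxy)-3-bromo-2-(formyloxy)phenoxy]-6-pentylbenzoate | O=COc1c(Br)cc(OCc2ccccc2)cc1Oc1c(OCc2ccccc2)cc(OCc2ccccc2)c(C(=O)OCc2ccccc2)c1CCCCC | intermediate
14 | benzyl 2,4-bis(benzyloxy)-5-[5-(benzyloxy)-3-bromo-2-hydroxyphenoxy]-6-pentylbenzoate | Oc1c(Br)cc(OCc2ccccc2)cc1Oc1c(OCc2ccccc2)cc(OCc2ccccc2)c(C(=O)OCc2ccccc2)c1CCCCC | intermediate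
15 | benzyl 2,4-bis(benzyloxy)-5-{5-(benzyloxy)-3-bromo-2-[(trimethylsilyl)oxy]phenoxy}-6-pentylbenzoate | C[Si](C)(C)Oc1c(Br)cc(OCc2ccccc2)cc1Oc1c(OCc2ccccc2)cc(OCc2ccccc2)c(C(=O)OCc2ccccc2)c1CCCCC | intermediate
16 | lithium 4-(benzyloxy)-2-(ring B aryloxy)-6-(trimethylsilyl)phenoxide | [Li]Oc1c([Si](C)(C)C)cc(OCc2ccccc2)cc1Oc1c(OCc2ccccc2)cc(OCc2ccccc2)c(C(=O)OCc2ccccc2)c1CCCCC | intermediate
17 | benzyl 2,4-bis(benzyloxy)-5-{5-(benzyloxy)-2-[(trifluoromethanesulfonyl)oxy]-3-(trimethylsilyl)phenoxy}-6-pentylbenzoate | C[Si](C)(C)c1cc(OCc2ccccc2)cc(Oc2c(OCc3ccccc3)cc(OCc3ccccc3)c(C(=O)OCc3ccccc3)c2CCCCC)c1OS(=O)(=O)C(F)(F)F | intermediate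
18 | diallyl malonate | C=CCOC(=O)CC(=O)OCC=C | starting material
19 | benzyl 2,4-bis(benzyloxy)-5-{[5-(benzyloxy)-2,3-didehydrophenyl]oxy}-6-pentylbenzoate (the aryne) | C1#CC(Oc2c(OCc3ccccc3)cc(OCc3ccccc3)c(C(=O)OCc3ccccc3)c2CCCCC)=CC(OCc2ccccc2)=C1 | intermediate
20 | benzyl 2,4-bis(benzyloxy)-5-{5-(benzyloxy)-2-[(allyloxy)carbonyl]-3-[2-(allyloxy)-2-oxoethyl]phenoxy}-6-pentylbenzoate | C=CCOC(=O)Cc1cc(OCc2ccccc2)cc(Oc2c(OCc3ccccc3)cc(OCc3ccccc3)c(C(=O)OCc3ccccc3)c2CCCCC)c1C(=O)OCC=C | intermediate
21 | hexanoyl chloride | CCCCCC(Cl)=O | starting material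
22 | benzyl 2,4-bis(benzyloxy)-5-{5-(benzyloxy)-2-[(allyloxy)carbonyl]-3-[1-(allyloxy)-1,3-dioxooctan-2-yl]phenoxy}-6-pentylbenzoate (racemic, enolisable) | CCCCCC(=O)C(C(=O)OCC=C)c1cc(OCc2ccccc2)cc(Oc2c(OCc3ccccc3)cc(OCc3ccccc3)c(C(=O)OCc3ccccc3)c2CCCCC)c1C(=O)OCC=C | intermediate
23 | 4-(benzyloxy)-2-(1-carboxy-2-oxoheptyl)-6-(ring B aryloxy)benzoic acid (racemic) | CCCCCC(=O)C(C(=O)O)c1cc(OCc2ccccc2)cc(Oc2c(OCc3ccccc3)cc(OCc3ccccc3)c(C(=O)OCc3ccccc3)c2CCCCC)c1C(=O)O | intermediate
24 | 4-(benzyloxy)-2-(2-oxoheptyl)-6-(ring B aryloxy)benzoic acid | CCCCCC(=O)Cc1cc(OCc2ccccc2)cc(Oc2c(OCc3ccccc3)cc(OCc3ccccc3)c(C(=O)OCc3ccccc3)c2CCCCC)c1C(=O)O | intermediate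
25 | benzyl 2,4-bis(benzyloxy)-5-{[6-(benzyloxy)-1-oxo-3-pentyl-1H-isochromen-8-yl]oxy}-6-pentylbenzoate | CCCCCc1cc2cc(OCc3ccccc3)cc(Oc3c(OCc4ccccc4)cc(OCc4ccccc4)c(C(=O)OCc4ccccc4)c3CCCCC)c2c(=O)o1 | intermediate
26 | 2,4-dihydroxy-5-[(6-hydroxy-1-oxo-3-pentyl-1H-isochromen-8-yl)oxy]-6-pentylbenzoic acid | CCCCCc1cc2cc(O)cc(Oc3c(O)cc(O)c(C(=O)O)c3CCCCC)c2c(=O)o1 | target

**Step count**

Total: 15 steps. Longest linear sequence: 13 steps (steps 1–5, then 8–15); steps 6–7 form the short branch.

**Steps most likely to fail**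

Step 11 (aryne insertion). The aryl anion at C8a may be protonated before it reaches the ester carbonyl, so that plain α-arylation of the malonate results; the enolate may also add in part at C8a. The fallback sets out from aldehyde 12 and comes back at 25, replacing steps 9–14 by alkyne chemistry. Compound 12 is oxidised (NaClO2, NaH2PO4, 2-methylbut-2-ene, t-BuOH/H2O) to 4-(benzyloxy)-2-bromo-6-(ring B aryloxy)benzoic acid F1. Methylation (MeI, K2CO3, DMF) gives methyl 4-(benzyloxy)-2-bromo-6-(ring B aryloxy)benzoate F2. Sonogashira coupling at the C4a bromide with hept-1-yne (PdCl2(PPh3)2, CuI, Et3N, DMF, 70 °C) gives methyl 4-(benzyloxy)-2-(hept-1-yn-1-yl)-6-(ring B aryloxy)benzoate F3. Acid-catalysed 6-endo-dig lactonisation of the ester carbonyl onto the alkyne (AgOTf cat. or CF3SO3H cat., wet 1,2-dichloroethane), with loss of methanol, should give 25, which is debenzylated as in step 15.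

Step 10 (retro-Brook silylation and triflation). Butyllithium or the aryllithium may add to the ring B benzyl ester, or the aryllithium may be quenched by a proton before silicon migrates, which would return debrominated phenol. The fallback sets out from silyl ether 15 and comes back at 17 without any organolithium. Palladium-catalysed C-silylation of the aryl bromide with hexamethyldisilane (Pd2(dba)3, 2-(di-tert-butylphosphino)biphenyl, LiOAc, DMF, 100 °C) and aqueous work-up should give 4-(benzyloxy)-2-(ring B aryloxy)-6-(trimethylsilyl)phenol F4. Triflation with Tf2O and pyridine in CH2Cl2 at 0 °C gives 17.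

Step 8 (SNAr). Addition of the doubly ortho-substituted phenoxide to the fluoroarene may be too slow, because the para benzyloxy group damps the activation by the formyl group, and the aldehyde may degrade at the temperature then needed. The fallback sets out from 7 and comes back at 12 by copper catalysis. 3,5-Dibromophenol is benzylated (BnBr, K2CO3) to 1-(benzyloxy)-3,5-dibromobenzene F5. Lithiation between the two bromines with LiN(i-Pr)2 at −78 °C and formylation with DMF give the symmetric 4-(benzyloxy)-2,6-dibromobenzaldehyde F6. Ullmann etherification of 7 with an excess of F6 (CuI, picolinic acid, K3PO4, DMSO, 90 °C), in which the ortho formyl group assists oxidative addition to copper, replaces one bromine and gives 12.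

**Further compounds**

F1 | step 11 | 4-(benzyloxy)-2-bromo-6-(ring B aryloxy)benzoic acid | OC(=O)c1c(Br)cc(OCc2ccccc2)cc1Oc1c(OCc2ccccc2)cc(OCc2ccccc2)c(C(=O)OCc2ccccc2)c1CCCCC
F2 | step 11 | methyl 4-(benzyloxy)-2-bromo-6-(ring B aryloxy)benzoate | COC(=O)c1c(Br)cc(OCc2ccccc2)cc1Oc1c(OCc2ccccc2)cc(OCc2ccccc2)c(C(=O)OCc2ccccc2)c1CCCCC
F3 | step 11 | methyl 4-(benzyloxy)-2-(hept-1-yn-1-yl)-6-(ring B aryloxy)benzoate | CCCCCC#Cc1cc(OCc2ccccc2)cc(Oc2c(OCc3ccccc3)cc(OCc3ccccc3)c(C(=O)OCc3ccccc3)c2CCCCC)c1C(=O)OC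
F4 | step 10 | 4-(benzyloxy)-2-(ring B aryloxy)-6-(trimethylsilyl)phenol | C[Si](C)(C)c1cc(OCc2ccccc2)cc(Oc2c(OCc3ccccc3)cc(OCc3ccccc3)c(C(=O)OCc3ccccc3)c2CCCCC)c1O
F5 | step 8 | 1-(benzyloxy)-3,5-dibromobenzene | Brc1cc(Br)cc(OCc2ccccc2)c1
F6 | step 8 | 4-(benzyloxy)-2,6-dibromobenzaldehyde | O=Cc1c(Br)cc(OCc2ccccc2)cc1Br
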